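(The numbers were set for the occasion; what happens was integrated by code.)

A solution with a solubility of 0.11 M cannot hold as product the 0.88 M that was charged, so I expected crystals to shape these flasks.

| flask | solid substrate | temperature | time |
|---|---|---|---|
| Thursday's | 0.88 M | 100 °C | 6.0 min |
| Sunday's | 0.88 M | 50 °C | 6.0 min |
| Saturday's | 0.88 M | 75 °C | 6.0 min |

    starting material + 2 product → 3 product (k1 = 0.091 M⁻² s⁻¹, Ea1 = 45.0 kJ mol⁻¹)
    solid substrate ⇌ starting material, rate k2*(cs2 - [starting material]) while solid is left; crystals form when [starting material] > cs2 (cs2 = 0.60 M, k2 = 0.068 s⁻¹)
    starting material → product (k3 = 2.5 × 10⁻⁴ s⁻¹, Ea3 = 90.0 kJ mol⁻¹)
    crystals ⇌ product, rate k4*(cs4 - [product]) while solid is left; crystals form when [product] > cs4 (cs4 = 0.11 M, k4 = 0.58 s⁻¹)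
    (constants at 50 °C)

- what is said of product includes crystals
- where a step has two of a species, its rate is k times that concentration squared, and two are used at each turn
- crystals, solid substrate is a solid; its amount is given per volume of the solution
- the list of constants is for 50 °C, to be carried to other temperatures by the activation energies
- at the start none of the solid substrate is in solution
- what has only dissolved of solid substrate counts as not reacted

1. the best flask by amount of product, in percent of the solid substrate charged; "all alike" if 1.5 percentage points covers them all (Thursday's / Sunday's / Saturday's / all alike)
2. amount of product at the end, in percent of the solid substrate charged, Thursday's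
3. amount of product at the end, in percent of the solid substrate charged, Sunday's
4. amount of product at the end, in percent of the solid substrate charged, Saturday's

I built the flask up by hand and counted in powers of ten. A first-order loss falls by a factor 10 in one decade, which takes 2.30 time constants. First I took the plain step alone, with all the charge dissolved, and Sunday's gave 8.61%.

Then I added the solid. Its time constant of 14.7 s is short against the 66.7 min of the plain step at Sunday's temperature, so in Sunday's I held c(starting material) near 0.60 M while solid was left. Sunday's product dropped to 0.0540 M, or 6.14%.

Then came the step in which product speeds its own making, autocatalysis, and the crystals. Integrated once over that straight rise, it lifted Sunday's to 0.0731 M, or 8.31%. That is less than the solubility, so I expected no crystals there.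

In a hotter flask c(product) reaches the solubility and stays near it. The loss of starting material is then pseudo-first-order, with a capped constant: the plain constant plus the autocatalytic constant times the solubility squared. For Saturday's this was 0.386 min⁻¹, a decade of 5.96 min. For Thursday's it was 1.96 min⁻¹. Thursday's decade time, the time in which the capped constant cuts c(starting material) by a factor 10, was 1.18 min.

Saturday's began with no product, so the capped constant could not count from the start. Its capped time constant of 155 s was longer than that of dissolving, so I held c(starting material) near 0.60 M in Saturday's while solid was left. I took the rise on the plain step alone: at 0.166 min⁻¹, product reached the solubility in 1.10 min. The 0.170 M of solid then remaining went at the solubility of the solid times the capped constant, and the decades counted from 1.84 min. Saturday's came to 86.3%. In Thursday's the plain step's time constant of 45.0 s stood too close to that of dissolving for c(starting material) to be held near 0.60 M, so I reckoned no start for it. The whole 6.0 min of Thursday's measured 5.08 decades of 1.18 min, so I expected hardly any starting material at its end.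

The forecast named Thursday's, with 99.9% there, 8.9% for Sunday's and 87% for Saturday's, against my 8.31% and 86.3% for the last two, and held that “the autocatalytic step settles to an almost first-order rate”.

The flasks gave >99.9% for Thursday's, 8.94% for Sunday's and 87.0% for Saturday's, so Thursday's was best. Sunday's ended with crystals at 0%.

The neighbouring flask was Thursday's read at 1.5 min, with 9.28% starting material, 90.7% product and solid substrate at 0%. From there to 3.00 min lay 1.27 decades of 1.18 min, so I reckoned 0.497% starting material, and Thursday's held 0.479%. The 2.54 decades from that reading to 6.00 min reckoned 0.00135%, and Thursday's stood at 0% starting material and >99.9% product.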